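**Plan**

1. Retrosynthesis: the tiglate C–O bond and the C4–C5 oxirane are removed first (leaving a Z C4=C5 olefin beside the C6 carbinol), then the exocyclic C11=C13 methylene. The C4=C5 bond of the ten-membered carbocycle is then cut with insertion of an SO2 group, the resulting 11-membered thiacycle is opened at S–C4, and the chain is cut at C1=C10 (Wittig), C8–C9 (allylation) and C6–C7 (aldol).
2. Forward: aldol, allylation and ozonolysis build the five-membered O-heterocycle on C7–C8 (masked γ-lactone) first. A Wittig reaction adds C1–C4, a thiolate closes the 11-membered sulfide (S between C5 and C4), and oxidation followed by a Ramberg–Bäcklund reaction deletes sulfur to leave the ten-membered 1(10),4-diene. Lactone, α-methylene, tiglate and oxirane are added last.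
3. Enabling feature: C4 (methyl-bearing) and C5 are adjacent ring carbons that end as an olefin-derived oxirane, so a sulfonyl bridge between them is a traceless one-atom spacer. The thiacycloundecene that carries it already holds the ring-trans C1=C10 olefin and the trans-fused tetrahydrofuran on C7–C8.
4. Stereochemistry: C6/C7 from an auxiliary-controlled titanium aldol; C8 from a BINOL–Ti allylation on the Felkin face; C1=C10 geometry from the α-silyloxy-ketone Wittig reaction; C4=C5 geometry from the cis-fused episulfone; C4/C5 of the oxirane from C6–OH-directed peracid epoxidation.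

Key step: step 17

Remark: locants C1–C15 are the germacrane locants of the target (C12 lactone carbonyl, C13 exocyclic methylene, C14 CH2O, C15 methyl).
Remark: two stereocentres that are erased later are carried as mixtures and have no descriptor in the SMILES: the lactol/acetal carbon C12 (oxidised in step 19) and C4 (becomes sp2 in step 17; racemic 17 is used).
Remark: anhydrous chloroacetaldehyde is freed from its commercial aqueous solution directly before use.

Step 1
Reactants: 1 (S)-4-benzylthiazolidine-2-thione; 2 pent-4-enoyl chloride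
Product: 3 (S)-1-(4-benzyl-2-thioxothiazolidin-3-yl)pent-4-en-1-one
Conditions: Et3N, DMAP (cat.), CH2Cl2, 0 °C → rt
Reagents that add atoms: none
Why: N-acylation of the chiral auxiliary; no stereocentre is touched.

Step 2
Reactants: 3; 4 chloroacetaldehyde
Product: 5 (2S,3S)-2-allyl-1-[(S)-4-benzyl-2-thioxothiazolidin-3-yl]-4-chloro-3-hydroxybutan-1-one (C6–OH and C7–allyl syn)
Conditions: TiCl4, i-Pr2NEt, NMP, CH2Cl2, 0 → −78 °C; then 4, −78 → 0 °C
Reagents that add atoms: none
Why: Titanium-enolate aldol of an N-acylthiazolidinethione in the Evans-syn mode: the Z-enolate should react through a chair transition state on the face away from the benzyl group, setting C7 and C6 together.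

Step 3
Reactants: 5
Product: 6 (2S,3S)-2-allyl-1-[(S)-4-benzyl-2-thioxothiazolidin-3-yl]-3-(tert-butyldimethylsilyloxy)-4-chlorobutan-1-one
Conditions: TBSOTf, 2,6-lutidine, CH2Cl2, −78 → 0 °C
Reagents that add atoms: tert-butyldimethylsilyl triflate CC(C)(C)[Si](C)(C)OS(=O)(=O)C(F)(F)F
Why: Silylation of the secondary alcohol; O6 stays masked until step 21 so that only O8 can later close onto C12.

Step 4
Reactants: 6
Product: 7 (2S,3S)-2-allyl-3-(tert-butyldimethylsilyloxy)-4-chlorobutanal
Conditions: DIBAL-H, CH2Cl2, −78 °C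
Reagents that add atoms: none
Why: Direct half-reduction of the N-acylthiazolidinethione to the aldehyde with release of the auxiliary; the low temperature should preserve the α-stereocentre C7.

Step 5
Reactants: 8 2-methylprop-2-en-1-ol
Product: 9 2-[(tributylstannyl)methyl]prop-2-en-1-ol
Conditions: n-BuLi (2.2 equiv), TMEDA, Et2O/hexane, 0 °C → rt; then Bu3SnCl, −78 °C → rt
Reagents that add atoms: tributyltin chloride CCCC[Sn](Cl)(CCCC)CCCC
Why: Allylic metalation of the alkoxide (O,C-dianion) and C-stannylation give the bifunctional allylstannane.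

Step 6
Reactants: 9
Product: 10 tert-butyldiphenyl({2-[(tributylstannyl)methyl]allyl}oxy)silane
Conditions: TBDPSCl, imidazole, DMF, rt
Reagents that add atoms: tert-butyldiphenylsilyl chloride CC(C)(C)[Si](Cl)(c1ccccc1)c1ccccc1
Why: Standard silylation of the primary alcohol (future C14–O).

Step 7
Reactants: 7; 10
Product: 11 (2S,3R,4S)-3-allyl-2-(tert-butyldimethylsilyloxy)-6-[(tert-butyldiphenylsilyloxy)methyl]-1-chlorohept-6-en-4-ol (C6, C7, C8 all-syn)
Conditions: (S)-BINOL (20 mol %), Ti(Oi-Pr)4 (10 mol %), 4 Å MS, CH2Cl2, −20 °C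
Reagents that add atoms: none
Why: Keck asymmetric allylation with a 2-substituted allylstannane: the (S)-BINOL–Ti complex should deliver the allyl group to the Si face of the aldehyde, which is also the Felkin face, so catalyst and substrate reinforce each other in setting C8.

Step 8
Reactants: 11
Product: 13 1-{(2S,3R)-3-[(S)-1-(tert-butyldimethylsilyloxy)-2-chloroethyl]-5-hydroxytetrahydrofuran-2-yl}-3-(tert-butyldiphenylsilyloxy)propan-2-one (lactol anomers), via bis-ozonide 12 (not isolated)
Conditions: O3, CH2Cl2, −78 °C; then PPh3, −78 °C → rt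
Reagents that add atoms: ozone [O-][O+]=O
Why: Ozonolysis cleaves both the vinyl and the 1,1-disubstituted olefin; the C12 aldehyde is captured by the only free hydroxyl (O8) as the five-membered lactol and the C10 ketone is unveiled.

Step 9
Reactants: 13
Product: 14 1-{(2S,3R)-3-[(S)-1-(tert-butyldimethylsilyloxy)-2-chloroethyl]-5-methoxytetrahydrofuran-2-yl}-3-(tert-butyldiphenylsilyloxy)propan-2-one (anomers)
Conditions: MeOH, PPTS (cat.), 0 °C → rt
Reagents that add atoms: methanol CO
Why: Acetalisation of the lactol fixes the O8–C12 bond as a base-stable 2-methoxytetrahydrofuran that has no acidic C–H, as required in steps 12–17.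

Step 10
Reactants: 15 5-chloropentan-2-one
Product: 16 (4-oxopentyl)triphenylphosphonium iodide
Conditions: PPh3, NaI, MeCN, reflux
Reagents that add atoms: triphenylphosphine c1ccc(cc1)P(c1ccccc1)c1ccccc1; sodium iodide [Na+].[I-]
Why: Finkelstein-assisted SN2 quaternisation of the phosphine at the primary carbon.

Step 11
Reactants: 16
Product: 17 (4-hydroxypentyl)triphenylphosphonium iodide (racemic)
Conditions: NaBH4, MeOH, 0 °C
Reagents that add atoms: none
Why: Borohydride reduction of the ketone leaves the phosphonium group intact; the new carbinol centre (C4) need not be controlled because it is erased in step 17.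

Step 12
Reactants: 14; 17
Product: 19 (Z)-7-{(2S,3R)-3-[(S)-1-(tert-butyldimethylsilyloxy)-2-chloroethyl]-5-methoxytetrahydrofuran-2-yl}-6-[(tert-butyldiphenylsilyloxy)methyl]hept-5-en-2-ol (C4 epimers), via ylide 18 (not isolated)
Conditions: 17, KHMDS (2 equiv per 17), THF, −78 → 0 °C; then 14, −78 → −20 °C
Reagents that add atoms: none
Why: Wittig reaction of an α-silyloxy ketone with a salt-free non-stabilised ylide (used as its δ-oxido form), a combination known to place the ylide chain cis to CH2OSi; C2 should therefore end cis to C14 and trans to C9, as in the target.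

Step 13
Reactants: 19
Product: 20 the C5 thioacetate of 19 (Cl replaced by SAc)
Conditions: KSAc, TBAI (cat.), DMF, 60 °C
Reagents that add atoms: potassium thioacetate CC(=O)[S-].[K+]
Why: Intermolecular SN2 displacement of the primary chloride by thioacetate, which can be forced with excess reagent; the free C4 hydroxyl does not interfere.

Step 14
Reactants: 20
Product: 21 the C4 methanesulfonate of 20
Conditions: MsCl, Et3N, CH2Cl2, 0 °C
Reagents that add atoms: methanesulfonyl chloride CS(Cl)(=O)=O
Why: Sulfonylation of the unhindered secondary alcohol; the thioester is not nucleophilic under these conditions.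

Step 15
Reactants: 21
Product: 23 11-membered cyclic sulfide (thiacycloundecene; S links C5 and C4; C4 methyl, C6 OTBS, trans-fused 2-methoxytetrahydrofuran on C7–C8, C10 CH2OTBDPS, ring-trans C1=C10), via thiol 22 (not isolated)
Conditions: Cs2CO3, MeOH/DMF (degassed), syringe-pump addition to ca. 2 mM, rt → 40 °C
Reagents that add atoms: none
Why: Methanolysis of the thioacetate gives a cesium thiolate that displaces the secondary mesylate intramolecularly (SN2, inversion at the transient C4 centre); high dilution and the cesium counter-ion favour cyclisation, as in established macrocyclic sulfide syntheses.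

Step 16
Reactants: 23
Product: 25 the cyclic sulfone (S,S-dioxide of 23), via sulfoxide 24 (not isolated)
Conditions: (NH4)6Mo7O24·4H2O (cat.), 30 % H2O2, MeOH, 0 °C → rt
Reagents that add atoms: hydrogen peroxide OO
Why: Molybdate-catalysed peroxide oxidation takes sulfide to sulfone and is known to spare trisubstituted olefins and silyl ethers.

Step 17
Reactants: 25
Product: 28 ten-membered (1(10) ring-trans, 4Z)-cyclodeca-1(10),4-diene (6-OTBS, 14-OTBDPS, C12 methyl acetal), via α-bromo sulfone 26 (not isolated), via episulfone 27 (not isolated)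
Conditions: KOH/Al2O3, CBr2F2, t-BuOH/CH2Cl2, 0 °C → rt
Reagents that add atoms: none
Why: Ramberg–Bäcklund reaction with in-situ halogenation: an α-sulfonyl carbanion is brominated by CBr2F2 (either α-bromo regioisomer serves), the α'-carbanion displaces bromide in a 1,3-elimination to the thiirane 1,1-dioxide, and cheletropic loss of SO2 gives C4=C5. The closest precedents are ring contractions of cyclic sulfones to cycloalkenes, including 11-membered thiacycles to ten-membered carbocycles, β-alkoxy thiepane dioxides to cyclohexenes, and S-glycoside dioxides to exo-glycals. The only ring closed is the transient three-membered episulfone (3-exo-tet), and its extrusion turns the 11-membered thiacycle into the ten-membered carbocycle. No stereocentre is created: C6, C7 and C8 are untouched, C4 is destroyed, and the olefin geometry follows from the episulfone, whose kinetic cis-fusion on the medium ring (ring arms C3 and C6 on the same side) should give the Z olefin while C1=C10 stays ring-trans. The step needs 1,3-elimination to win over β-elimination of the C6 silyloxy group and cis- over trans-episulfone formation. It relies on the sulfone α-hydrogens being the only acidic C–H (C12 is an acetal, not a lactone), on silyloxide being a poor leaving group, on the low temperature, and on the mild heterogeneous base, which should not equilibrate the episulfone.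

Step 18
Reactants: 28
Product: 29 the C12 lactol of 28 (anomers)
Conditions: AcOH/THF/H2O (3:1:1), rt → 35 °C
Reagents that add atoms: water O
Why: Mild acid hydrolysis of the 2-methoxytetrahydrofuran acetal; the secondary TBS and primary TBDPS ethers should survive, and the temperature is kept low to avoid Cope or transannular reactions of the 1,5-diene.

Step 19
Reactants: 29
Product: 30 trans-fused 8,12-γ-lactone (6-OTBS, 14-OTBDPS, 1(10),4-diene)
Conditions: TPAP (cat.), NMO, 4 Å MS, CH2Cl2, rt
Reagents that add atoms: none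
Why: Ley–Griffith oxidation of a lactol to the lactone under neutral conditions; O6 is still silylated, so only the 8,12-lactone can form.

Step 20
Reactants: 30; 31 N,N-dimethylmethyleneiminium iodide (Eschenmoser's salt)
Product: 34 α-methylene lactone (6-OTBS, 14-OTBDPS), via Mannich base 32 (not isolated), via methiodide 33 (not isolated)
Conditions: LDA, THF, −78 °C; 31, −78 °C → rt; then MeI, MeOH, rt; then aq. NaHCO3/CH2Cl2
Reagents that add atoms: none
Why: Mannich reaction of the lactone lithium enolate at C11, N-quaternisation and β-elimination of trimethylamine give the exocyclic methylene; C11 is the only enolisable position and no leaving group sits on C7.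

Step 21
Reactants: 34
Product: 35 6,14-diol (α-methylene lactone, 1(10),4-diene)
Conditions: HF·pyridine, pyridine, THF, 0 °C → rt
Reagents that add atoms: none
Why: Fluoride cleavage of both silyl ethers under buffered, non-basic conditions, which should avoid acyl migration of the lactone to O6.

Step 22
Reactants: 35; 36 (E)-2-methylbut-2-enoyl chloride (tigloyl chloride)
Product: 37 14-O-tigloyl 6-hydroxy diene lactone
Conditions: 36 (1.1 equiv), 2,4,6-collidine, CH2Cl2, −40 → 0 °C
Reagents that add atoms: none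
Why: Selective acylation of the primary allylic hydroxyl over the hindered secondary C6 hydroxyl with an acid chloride and a weak hindered base, which should also avoid deconjugation of the tigloyl group.

Step 23
Reactants: 37
Product: 38 CNP0116446.1, (4S,5R,6S,7S,8S)-4,5-epoxy-6-hydroxy-14-(tigloyloxy)germacra-1(10),11(13)-dien-12,8-olide
Conditions: mCPBA, NaHCO3, CH2Cl2, 0 °C
Reagents that add atoms: 3-chloroperbenzoic acid OOC(=O)c1cccc(Cl)c1
Why: Henbest-type hydroxyl-directed peracid epoxidation: 1,3-allylic strain in the Z-allylic alcohol puts H6 in the olefin plane, and the peracid, hydrogen-bonded to O6–H, attacks the open face (threo product, O trans to OH in the ring), setting C4 and C5. The C1=C10 olefin is deactivated by the allylic ester and the two conjugated olefins are electron-poor.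

**Compound list**

1 | (S)-4-benzylthiazolidine-2-thione | S=C1N[C@@H](Cc2ccccc2)CS1 | starting material
2 | pent-4-enoyl chloride | C=CCCC(Cl)=O | starting material
3 | (S)-1-(4-benzyl-2-thioxothiazolidin-3-yl)pent-4-en-1-one | C=CCCC(=O)N1C(=S)SC[C@@H]1Cc1ccccc1 | intermediate
4 | chloroacetaldehyde | ClCC=O | starting material
5 | (2S,3S)-2-allyl-1-[(S)-4-benzyl-2-thioxothiazolidin-3-yl]-4-chloro-3-hydroxybutan-1-one | ClC[C@@H](O)[C@H](CC=C)C(=O)N1C(=S)SC[C@@H]1Cc1ccccc1 | intermediate
6 | TBS ether of 5 | ClC[C@@H](O[Si](C)(C)C(C)(C)C)[C@H](CC=C)C(=O)N1C(=S)SC[C@@H]1Cc1ccccc1 | intermediate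
7 | (2S,3S)-2-allyl-3-(tert-butyldimethylsilyloxy)-4-chlorobutanal | ClC[C@@H](O[Si](C)(C)C(C)(C)C)[C@H](CC=C)C=O | intermediate
8 | 2-methylprop-2-en-1-ol | C=C(C)CO | starting material
9 | 2-[(tributylstannyl)methyl]prop-2-en-1-ol | C=C(CO)C[Sn](CCCC)(CCCC)CCCC | intermediate
10 | tert-butyldiphenyl({2-[(tributylstannyl)methyl]allyl}oxy)silane | C=C(CO[Si](c1ccccc1)(c1ccccc1)C(C)(C)C)C[Sn](CCCC)(CCCC)CCCC | intermediate
11 | (2S,3R,4S)-3-allyl-2-(tert-butyldimethylsilyloxy)-6-[(tert-butyldiphenylsilyloxy)methyl]-1-chlorohept-6-en-4-ol | ClC[C@@H](O[Si](C)(C)C(C)(C)C)[C@H](CC=C)[C@@H](O)CC(=C)CO[Si](c1ccccc1)(c1ccccc1)C(C)(C)C | intermediate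
12 | bis(1,2,4-trioxolane) from 11 (bis-ozonide) | ClC[C@@H](O[Si](C)(C)C(C)(C)C)[C@H](CC1OCOO1)[C@@H](O)CC1(CO[Si](c2ccccc2)(c2ccccc2)C(C)(C)C)OCOO1 | intermediate (not isolated)
13 | keto lactol: 1-{(2S,3R)-3-[(S)-1-(tert-butyldimethylsilyloxy)-2-chloroethyl]-5-hydroxytetrahydrofuran-2-yl}-3-(tert-butyldiphenylsilyloxy)propan-2-one | ClC[C@@H](O[Si](C)(C)C(C)(C)C)[C@@H]1CC(O)O[C@H]1CC(=O)CO[Si](c1ccccc1)(c1ccccc1)C(C)(C)C | intermediate
14 | methyl acetal of 13 (5-methoxytetrahydrofuran) | ClC[C@@H](O[Si](C)(C)C(C)(C)C)[C@@H]1CC(OC)O[C@H]1CC(=O)CO[Si](c1ccccc1)(c1ccccc1)C(C)(C)C | intermediate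
15 | 5-chloropentan-2-one | CC(=O)CCCCl | starting material
16 | (4-oxopentyl)triphenylphosphonium iodide | CC(=O)CCC[P+](c1ccccc1)(c1ccccc1)c1ccccc1.[I-] | intermediate
17 | (4-hydroxypentyl)triphenylphosphonium iodide (racemic) | CC(O)CCC[P+](c1ccccc1)(c1ccccc1)c1ccccc1.[I-] | intermediate
18 | potassium 5-(triphenylphosphoranylidene)pentan-2-olate (oxido ylide) | CC([O-])CC[CH-][P+](c1ccccc1)(c1ccccc1)c1ccccc1.[K+] | intermediate (not isolated)
19 | (Z)-7-{(2S,3R)-3-[(S)-1-(tert-butyldimethylsilyloxy)-2-chloroethyl]-5-methoxytetrahydrofuran-2-yl}-6-[(tert-butyldiphenylsilyloxy)methyl]hept-5-en-2-ol | ClC[C@@H](O[Si](C)(C)C(C)(C)C)[C@@H]1CC(OC)O[C@H]1C/C(CO[Si](c1ccccc1)(c1ccccc1)C(C)(C)C)=C/CCC(C)O | intermediate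
20 | C5 thioacetate of 19 | CC(=O)SC[C@@H](O[Si](C)(C)C(C)(C)C)[C@@H]1CC(OC)O[C@H]1C/C(CO[Si](c1ccccc1)(c1ccccc1)C(C)(C)C)=C/CCC(C)O | intermediate
21 | C4 methanesulfonate of 20 | CC(=O)SC[C@@H](O[Si](C)(C)C(C)(C)C)[C@@H]1CC(OC)O[C@H]1C/C(CO[Si](c1ccccc1)(c1ccccc1)C(C)(C)C)=C/CCC(C)OS(C)(=O)=O | intermediate
22 | C5 thiol of 21 | SC[C@@H](O[Si](C)(C)C(C)(C)C)[C@@H]1CC(OC)O[C@H]1C/C(CO[Si](c1ccccc1)(c1ccccc1)C(C)(C)C)=C/CCC(C)OS(C)(=O)=O | intermediate (not isolated)
23 | 11-membered cyclic sulfide (S between C5 and C4) | S1C[C@@H](O[Si](C)(C)C(C)(C)C)[C@@H]2CC(OC)O[C@H]2C/C(CO[Si](c2ccccc2)(c2ccccc2)C(C)(C)C)=C/CCC1C | intermediate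
24 | cyclic sulfoxide of 23 | O=S1C[C@@H](O[Si](C)(C)C(C)(C)C)[C@@H]2CC(OC)O[C@H]2C/C(CO[Si](c2ccccc2)(c2ccccc2)C(C)(C)C)=C/CCC1C | intermediate (not isolated)
25 | 11-membered cyclic sulfone | O=S1(=O)C[C@@H](O[Si](C)(C)C(C)(C)C)[C@@H]2CC(OC)O[C@H]2C/C(CO[Si](c2ccccc2)(c2ccccc2)C(C)(C)C)=C/CCC1C | intermediate
26 | α-bromo sulfone (C5 regioisomer shown) | O=S1(=O)C(Br)[C@@H](O[Si](C)(C)C(C)(C)C)[C@@H]2CC(OC)O[C@H]2C/C(CO[Si](c2ccccc2)(c2ccccc2)C(C)(C)C)=C/CCC1C | intermediate (not isolated)
27 | cis-fused thiirane 1,1-dioxide across C4–C5 (one cis-fused face shown) | O=S1(=O)[C@@H]2[C@@H](O[Si](C)(C)C(C)(C)C)[C@@H]3CC(OC)O[C@H]3C/C(CO[Si](c3ccccc3)(c3ccccc3)C(C)(C)C)=C/CC[C@]12C | intermediate (not isolated)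
28 | ten-membered 1(10),4-diene, 6-OTBS, 14-OTBDPS, C12 methyl acetal | C/C1=C/[C@@H](O[Si](C)(C)C(C)(C)C)[C@@H]2CC(OC)O[C@H]2C/C(CO[Si](c2ccccc2)(c2ccccc2)C(C)(C)C)=C/CC1 | intermediate
29 | C12 lactol of 28 | C/C1=C/[C@@H](O[Si](C)(C)C(C)(C)C)[C@@H]2CC(O)O[C@H]2C/C(CO[Si](c2ccccc2)(c2ccccc2)C(C)(C)C)=C/CC1 | intermediate
30 | 8,12-lactone, 6-OTBS, 14-OTBDPS | C/C1=C/[C@@H](O[Si](C)(C)C(C)(C)C)[C@@H]2CC(=O)O[C@H]2C/C(CO[Si](c2ccccc2)(c2ccccc2)C(C)(C)C)=C/CC1 | intermediate
31 | N,N-dimethylmethyleneiminium iodide | C=[N+](C)C.[I-] | starting material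
32 | 11-(dimethylaminomethyl) lactone (Mannich base) | C/C1=C/[C@@H](O[Si](C)(C)C(C)(C)C)[C@@H]2C(CN(C)C)C(=O)O[C@H]2C/C(CO[Si](c2ccccc2)(c2ccccc2)C(C)(C)C)=C/CC1 | intermediate (not isolated)
33 | trimethylammonium iodide of 32 | C/C1=C/[C@@H](O[Si](C)(C)C(C)(C)C)[C@@H]2C(C[N+](C)(C)C)C(=O)O[C@H]2C/C(CO[Si](c2ccccc2)(c2ccccc2)C(C)(C)C)=C/CC1.[I-] | intermediate (not isolated)
34 | α-methylene lactone, 6-OTBS, 14-OTBDPS | C/C1=C/[C@@H](O[Si](C)(C)C(C)(C)C)[C@@H]2C(=C)C(=O)O[C@H]2C/C(CO[Si](c2ccccc2)(c2ccccc2)C(C)(C)C)=C/CC1 | intermediate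
35 | 6,14-dihydroxy α-methylene lactone diene | C/C1=C/[C@@H](O)[C@@H]2C(=C)C(=O)O[C@H]2C/C(CO)=C/CC1 | intermediate
36 | (E)-2-methylbut-2-enoyl chloride | C/C=C(\C)C(Cl)=O | starting material
37 | 14-O-tigloyl-6-hydroxy diene lactone | C/C1=C/[C@@H](O)[C@@H]2C(=C)C(=O)O[C@H]2C/C(COC(=O)/C(C)=C/C)=C/CC1 | intermediate
38 | CNP0116446.1 | C=C1C(=O)O[C@H]2C/C(COC(=O)/C(C)=C/C)=C/CC[C@]3(C)O[C@@H]3[C@@H](O)[C@H]12 | target

**Step count**

Total steps: 23. Longest linear sequence: 19 steps (steps 1–4, 7–9, 12–23, from compound 1).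

**Steps most likely to fail**

1. Step 17 (ring contraction). The C5 carbanion may expel the C6 silyloxide (β-elimination to a vinyl sulfone) before bromination and 1,3-elimination, or the episulfone may close trans-fused and give the E isomer at C4=C5. The fallback sets out from 25 and comes back at 28; it makes the C6 oxygen the leaving group instead of a bystander. Selective removal of the secondary TBS ether of 25 (HF·pyridine, 0 °C; the primary TBDPS ether is kept) gives the β-hydroxy sulfone F1. Its O,C-dianion (n-BuLi, 2.2 equiv, THF, −78 °C; an alkoxide cannot be eliminated) is chlorinated at C5 with hexachloroethane, and on warming the chlorohydrin alkoxide closes to the α,β-epoxy sulfone F2 (ring-closing half of a Darzens reaction). LiOt-Bu in THF then effects the epoxy-Ramberg–Bäcklund reaction (C4 carbanion opens the oxirane at C5, episulfone, loss of SO2) to the ring-contracted Z-allylic alcohol F3. TBSOTf/2,6-lutidine returns 28.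

2. Step 15 (macrocyclisation). Intermolecular S-alkylation or disulfide formation may outrun closure of the 11-membered ring at a secondary carbon, and elimination of the mesylate may compete. The fallback sets out from 19 and comes back at 23; it closes the other C–S bond by strain-driven epoxide opening. Mitsunobu reaction of 19 with thioacetic acid (PPh3, DIAD) puts sulfur on C4 to give thioacetate F4. HF·pyridine frees the C6 hydroxyl to give chlorohydrin F5. Cs2CO3 in MeOH/DMF at high dilution converts the chlorohydrin into the terminal C5–C6 epoxide, and the cesium thiolate opens it at the primary carbon C5 to give hydroxy sulfide F6. Silylation (TBSOTf, 2,6-lutidine) gives 23.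

3. Step 23 (epoxidation). The strained ring-trans C1=C10 olefin may compete for the peracid, or delivery to C4=C5 may occur from the wrong face. The fallback sets out from 34 and comes back at 38; it installs the oxirane before the ester with a metal-alkoxide-directed oxidant that acts only on the olefin of an allylic alcohol. Removal of only the secondary TBS ether of 34 (HF·pyridine, 0 °C) gives allylic alcohol F7, in which C14 still carries the bulky silyl ether. Ti(Oi-Pr)4/t-BuOOH (CH2Cl2, −20 °C), threo-selective for Z-allylic alcohols with 1,3-allylic strain, gives epoxy alcohol F8. Buffered fluoride (TBAF/AcOH) gives epoxy diol F9. Selective acylation of the primary hydroxyl with 36 and 2,4,6-collidine gives 38.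

**Further compounds**

F1 | step 17 | β-hydroxy sulfone (6-OH, 14-OTBDPS, C12 methyl acetal) | O=S1(=O)C[C@@H](O)[C@@H]2CC(OC)O[C@H]2C/C(CO[Si](c2ccccc2)(c2ccccc2)C(C)(C)C)=C/CCC1C
F2 | step 17 | α,β-epoxy sulfone (oxirane across C5–C6) | O=S1(=O)C2O[C@H]2[C@@H]3CC(OC)O[C@H]3C/C(CO[Si](c3ccccc3)(c3ccccc3)C(C)(C)C)=C/CCC1C
F3 | step 17 | ring-contracted Z-allylic alcohol (6-OH, 14-OTBDPS, C12 methyl acetal) | C/C1=C/[C@@H](O)[C@@H]2CC(OC)O[C@H]2C/C(CO[Si](c2ccccc2)(c2ccccc2)C(C)(C)C)=C/CC1
F4 | step 15 | C4 thioacetate of the C5 chloride (6-OTBS) | ClC[C@@H](O[Si](C)(C)C(C)(C)C)[C@@H]1CC(OC)O[C@H]1C/C(CO[Si](c1ccccc1)(c1ccccc1)C(C)(C)C)=C/CCC(C)SC(C)=O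
F5 | step 15 | chlorohydrin thioacetate (6-OH) | ClC[C@@H](O)[C@@H]1CC(OC)O[C@H]1C/C(CO[Si](c1ccccc1)(c1ccccc1)C(C)(C)C)=C/CCC(C)SC(C)=O
F6 | step 15 | 11-membered cyclic sulfide with free 6-OH | S1C[C@@H](O)[C@@H]2CC(OC)O[C@H]2C/C(CO[Si](c2ccccc2)(c2ccccc2)C(C)(C)C)=C/CCC1C
F7 | step 23 | 6-hydroxy-14-OTBDPS α-methylene lactone diene | C/C1=C/[C@@H](O)[C@@H]2C(=C)C(=O)O[C@H]2C/C(CO[Si](c2ccccc2)(c2ccccc2)C(C)(C)C)=C/CC1
F8 | step 23 | 4,5-epoxy-6-hydroxy-14-OTBDPS lactone | C=C1C(=O)O[C@H]2C/C(CO[Si](c3ccccc3)(c3ccccc3)C(C)(C)C)=C/CC[C@]3(C)O[C@@H]3[C@@H](O)[C@H]12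
F9 | step 23 | 4,5-epoxy-6,14-dihydroxy lactone | C=C1C(=O)O[C@H]2C/C(CO)=C/CC[C@]3(C)O[C@@H]3[C@@H](O)[C@H]12
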